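**Retrosynthetic overview**

1. Longipinane numbering is used: C1 ketone, C2=C3 with CH3 on C3, C4 and C11 bridgeheads, C5 the cyclobutane CH, C6 C(CH3)2, C7 the tiglate carbon, C8 CH2, C9 the senecioate carbon, C10 the quaternary C–CH3. The plan rests on the C4–C5 bond, two neighbouring CH groups that belong both to the six-membered ring C11–C1–C2–C3–C4–C5 and to the seven-membered ring C4–C5–C6–C7–C8–C9–C10, and on the C7 carbinol next to C6(CH3)2, which is the carbinol of pantolactone.
2. Esters last: the C9 senecioate by acylation; the C7 tiglate and the C9 hydrogen together by Evans–Tishchenko reduction of the C7-hydroxy C9-ketone with tiglaldehyde (7,9-anti).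
3. Four-membered ring: the C10–C11 bond by oxidative coupling of the C9 and C1 enol silanes. The C9 ketone with CH3 on C10 is derived from the C10 ketone (C9 hydroxylation, C10 methylenation, oxidation, 1,4-hydrosilylation); the C1 enone comes from Saegusa oxidation.
4. Six-membered ring: Diels–Alder reaction of cycloheptenone 11 (C10 ketone, C4=C5) with 2-silyloxy diene 14 forms C5–C11 and C4–C3 on the face anti to the C7 silyloxy group.
5. Seven-membered ring: ring-closing metathesis of a dienone built from (S)-pantolactone. Ring order: seven, then six, then four.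

Key step: step 10

Remark on the chemistry: (S)-pantolactone is taken as commercially available; C9 is formed as a mixture of epimers in step 11, is carried as such until it becomes trigonal in step 16, and is set for good in step 21.

**Route**

Step 1
Reactants: 1 (S)-pantolactone
Product: 2 (3S)-3-(tert-butyldimethylsilyloxy)-4,4-dimethyloxolan-2-one
Conditions: TBSCl, imidazole, DMF, 23 °C
Reagents that add atoms: tert-butyldimethylsilyl chloride, CC(C)(C)[Si](C)(C)Cl
Why: Silyl ether formation at the only hydroxyl group covers the C7 oxygen with the bulky group that later directs the cycloaddition, and the stereocentre is not involved.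

Step 2
Reactants: 2 (3S)-3-(tert-butyldimethylsilyloxy)-4,4-dimethyloxolan-2-one
Product: 3 (3S)-3-(tert-butyldimethylsilyloxy)-4,4-dimethyloxolan-2-ol (lactol, anomer mixture)
Conditions: i-Bu2AlH, CH2Cl2, −78 °C; aq. potassium sodium tartrate
Reagents that add atoms: none
Why: Partial reduction of the lactone by the aluminium hydride stops at the lactol because the tetrahedral aluminium hemiacetal is stable at −78 °C and is released only on work-up, and C7 is untouched.

Step 3
Reactants: 3 (3S)-3-(tert-butyldimethylsilyloxy)-4,4-dimethyloxolan-2-ol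
Product: 5 (2E,4R)-4-(tert-butyldimethylsilyloxy)-6-hydroxy-N-methoxy-N,5,5-trimethylhex-2-enamide, via open-chain hydroxy aldehyde 4 (not isolated)
Conditions: Ph3P=CHC(O)N(OMe)Me, toluene, 90 °C
Reagents that add atoms: N-methoxy-N-methyl-2-(triphenylphosphoranylidene)acetamide, CON(C)C(=O)C=P(c1ccccc1)(c1ccccc1)c1ccccc1
Why: Wittig olefination of the lactol through its ring-opened aldehyde tautomer with a stabilised ylide should give the E-alkene, and because the medium stays neutral neither silyl migration to the freed primary hydroxyl nor oxa-Michael closure onto the weakly electrophilic unsaturated amide is expected.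

Step 4
Reactants: 5 (2E,4R)-4-(tert-butyldimethylsilyloxy)-6-hydroxy-N-methoxy-N,5,5-trimethylhex-2-enamide
Product: 6 (4R)-4-(tert-butyldimethylsilyloxy)-6-hydroxy-N-methoxy-N,5,5-trimethylhexanamide
Conditions: H2 (1 atm), Pd/C, EtOAc, 23 °C
Reagents that add atoms: none
Why: Heterogeneous catalytic hydrogenation saturates the C8=C9 bond, the only group reducible under these conditions, and so turns the lactone carbonyl carbon of 1 into the C8 methylene group.

Step 5
Reactants: 6 (4R)-4-(tert-butyldimethylsilyloxy)-6-hydroxy-N-methoxy-N,5,5-trimethylhexanamide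
Product: 7 (4R)-4-(tert-butyldimethylsilyloxy)-N-methoxy-N,5,5-trimethyl-6-oxohexanamide
Conditions: Dess–Martin periodinane, CH2Cl2, 0 to 23 °C
Reagents that add atoms: none
Why: Dess–Martin oxidation of the neopentyl primary alcohol gives an aldehyde that has no alpha hydrogen and so can neither enolise nor eliminate the silyloxy group.

Step 6
Reactants: 7 (4R)-4-(tert-butyldimethylsilyloxy)-N-methoxy-N,5,5-trimethyl-6-oxohexanamide
Product: 8 (4R)-4-(tert-butyldimethylsilyloxy)-N-methoxy-N,5,5-trimethylhept-6-enamide
Conditions: Ph3PCH3Br, KN(SiMe3)2, THF, 0 °C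
Reagents that add atoms: methyltriphenylphosphonium bromide, C[P+](c1ccccc1)(c1ccccc1)c1ccccc1.[Br-]
Why: Wittig methylenation is fast at the aldehyde and leaves the much less electrophilic Weinreb amide alone at 0 °C, which places the vinyl group (C5) on the quaternary carbon C6.

Step 7
Reactants: 8 (4R)-4-(tert-butyldimethylsilyloxy)-N-methoxy-N,5,5-trimethylhept-6-enamide
Product: 10 (6R)-6-(tert-butyldimethylsilyloxy)-7,7-dimethylnona-1,8-dien-3-one, via magnesium chelate 9 (not isolated)
Conditions: CH2=CHMgBr, THF, −78 to 0 °C; cold 1 M HCl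
Reagents that add atoms: vinylmagnesium bromide, C=C[Mg]Br
Why: Weinreb ketone synthesis, in which the vinyl Grignard reagent adds only once because the five-membered magnesium chelate holds the tetrahedral adduct until the cold acidic quench, which also keeps the freed amine from adding to the vinyl ketone.

Step 8
Reactants: 10 (6R)-6-(tert-butyldimethylsilyloxy)-7,7-dimethylnona-1,8-dien-3-one
Product: 11 (5R)-5-(tert-butyldimethylsilyloxy)-4,4-dimethylcyclohept-2-en-1-one
Conditions: second-generation Grubbs catalyst RuCl2(=CHPh)(PCy3)(H2IMes) (5 mol%), CH2Cl2 (0.005 M), 40 °C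
Reagents that add atoms: none
Why: Ring-closing olefin metathesis with loss of ethylene should close the seven-membered ring, helped by the gem-dimethyl group, and the ring size allows only the cis C4=C5 alkene.

Step 9
Reactants: 12 (E)-pent-3-en-2-one
Product: 14 (E)-2-(tert-butyldimethylsilyloxy)penta-1,3-diene, via lithium dienolate 13 (not isolated)
Conditions: LiN(i-Pr)2, THF, −78 °C; TBSCl, DMPU, −78 to 0 °C
Reagents that add atoms: tert-butyldimethylsilyl chloride, CC(C)(C)[Si](C)(C)Cl
Why: Kinetic enolisation at the acetyl methyl group followed by O-silylation (silyl enol ether formation) gives the cross-conjugated 2-silyloxy diene and not the linear isomer, with the E alkene unchanged.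

Step 10
Reactants: 11 (5R)-5-(tert-butyldimethylsilyloxy)-4,4-dimethylcyclohept-2-en-1-one; 14 (E)-2-(tert-butyldimethylsilyloxy)penta-1,3-diene
Product: 15 cis-fused bicyclo[5.4.0]undecenone: C10 ketone, C1 TBS enol ether (C1=C2), C3 methyl cis to C10, C7 OTBS, H4 and H5 cis and on the same face as the C7 oxygen
Conditions: EtAlCl2 (0.5 equiv), 14 (3 equiv), CH2Cl2–toluene, −78 to −30 °C; Et3N, aq. NaHCO3
Reagents that add atoms: none
Why: EtAlCl2 binds the C10 carbonyl and polarises the C4=C5 bond, so that the diene CH2 next to the silyloxy carbon (C11, its nucleophilic end) bonds to the beta carbon C5 and the methyl-bearing terminus C3 bonds to the alpha carbon C4 in a concerted but asynchronous [4+2] cycloaddition; the closest known reaction type is the aluminium-promoted Diels–Alder reaction of 2-silyloxy-1,3-dienes with 4,4-dialkylcycloalkenones. The six-membered ring C11–C1–C2–C3–C4–C5 is closed by intermolecular suprafacial addition across the cis double bond of the seven-membered ring, which fixes H4 and H5 cis (cis ring fusion). C4 and C5 are set by the face of approach: if the C7 silyloxy group is pseudoequatorial, the C6 methyl group on its side of the ring is pseudoaxial and covers that face of C5, and if it is pseudoaxial it covers that face itself, so the diene should add anti to the C7–O bond, which is the relation of the target. C3 is set by the endo transition state (carbonyl under the diene, methyl cis to C10) and is of no consequence because it becomes trigonal in step 14. The regiochemistry needed is secured twice, since the 2-silyloxy group and the terminal methyl group direct the same way. The step needs strong activation because C5 is neopentyl, and the tert-butyldimethylsilyl enol ether is used because it should survive the Lewis acid and the bases of the next steps while marking C1 for oxygen.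

Step 11
Reactants: 15 cis-fused bicyclic ketone (C10 ketone, C1 TBS enol ether)
Product: 17 C9-hydroxy C10-ketone (C9 epimers), via potassium enolate 16 (not isolated)
Conditions: KN(SiMe3)2, THF, −78 °C; 2-(phenylsulfonyl)-3-phenyloxaziridine, −78 °C; AcOH
Reagents that add atoms: 2-(phenylsulfonyl)-3-phenyloxaziridine, O=S(=O)(c1ccccc1)N1OC1c1ccccc1
Why: Enolate hydroxylation with an N-sulfonyloxaziridine (Davis oxidation), in which the hindered base removes a proton kinetically from the C9 methylene group and not from the C4 methine, so that C4 keeps its configuration, while the enol silane is inert to both reagents at −78 °C and the C9 epimer mixture is of no consequence.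

Step 12
Reactants: 17 C9-hydroxy C10-ketone
Product: 18 C9 triethylsilyl ether of 17
Conditions: Et3SiCl, imidazole, DMF, 0 °C
Reagents that add atoms: triethylsilyl chloride, CC[Si](Cl)(CC)CC
Why: Silyl ether formation protects the C9 hydroxyl, so that the alpha-ketol cannot rearrange and the methylenation reagent of the next step is not consumed.

Step 13
Reactants: 18 C9 triethylsilyl ether of the C10 ketone
Product: 19 exocyclic alkene (C10=CH2) with C9 OTES, C1 TBS enol ether and C7 OTBS
Conditions: Cp2TiMe2 (3 equiv), toluene, 70 °C, dark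
Reagents that add atoms: dimethyltitanocene, C[Ti](C)(C1C=CC=C1)C1C=CC=C1
Why: Petasis methylenation converts the hindered C10 ketone into the exocyclic alkene without base, so the alpha stereocentre C4 is not epimerised and the silyl ethers and the enol silane are left alone.

Step 14
Reactants: 19 exocyclic alkene with C1 TBS enol ether
Product: 20 C1 enone (C2=C3, CH3 on C3) with C10=CH2, C9 OTES and C7 OTBS
Conditions: Pd(OAc)2 (1.1 equiv), MeCN, 23 °C
Reagents that add atoms: none
Why: Saegusa oxidation, in which divalent palladium takes the place of silicon to give the C2-bound palladium enolate and beta-hydride elimination of H3 gives the C1 enone with the methyl group on C3, removing the C3 stereocentre; it is run only now, when C10 is no longer a carbonyl group, so that H4 is never alpha to one ketone and gamma to another.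

Step 15
Reactants: 20 C1 enone with C9 OTES
Product: 21 allylic alcohol (C9 OH, C10=CH2) of the C1 enone
Conditions: PPTS (cat.), MeOH–CH2Cl2, 0 °C
Reagents that add atoms: none
Why: Acid-catalysed methanolysis (silyl ether cleavage) removes the secondary triethylsilyl ether selectively, the neopentyl tert-butyldimethylsilyl ether at C7 being far slower.

Step 16
Reactants: 21 allylic alcohol of the C1 enone
Product: 22 alpha-methylene ketone (C9 ketone, C10=CH2) with C1 enone and C7 OTBS
Conditions: Dess–Martin periodinane, CH2Cl2, 0 °C
Reagents that add atoms: none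
Why: Dess–Martin oxidation of the allylic alcohol gives the alpha-methylene ketone under neutral conditions, which avoids moving the exocyclic alkene into the ring, and C9 becomes trigonal.

Step 17
Reactants: 22 alpha-methylene ketone
Product: 23 C9 triethylsilyl enol ether (C9=C10, CH3 on C10) of the C1 enone
Conditions: Et3SiH, RhCl(PPh3)3 (2 mol%), benzene, 50 °C
Reagents that add atoms: triethylsilane, CC[SiH](CC)CC
Why: Rhodium-catalysed 1,4-hydrosilylation (conjugate hydrosilylation) of the s-cis alpha-methylene ketone delivers hydrogen to the exocyclic CH2 and silicon to oxygen, which gives the tetrasubstituted C9 enol silane as a single regioisomer and creates the C10 methyl group, while the s-trans, beta,beta-disubstituted C1 enone should react much more slowly.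

Step 18
Reactants: 23 C9 triethylsilyl enol ether of the C1 enone
Product: 25 bis(enol silane): C9 OTES (C9=C10), C1 OTMS (C1=C11), C2=C3, via lithium dienolate 24 (not isolated)
Conditions: LiN(i-Pr)2, THF, −78 °C; Me3SiCl, −78 to 0 °C
Reagents that add atoms: trimethylsilyl chloride, C[Si](C)(C)Cl
Why: Kinetic deprotonation of the enone at the alpha-prime carbon C11 (cross-conjugated dienolate) and O-silylation, made clean by the fact that the C9 carbonyl is masked as its enol silane and so can neither be enolised towards C8 nor lose the beta silyloxy group at C7.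

Step 19
Reactants: 25 bis(enol silane)
Product: 26 7-(tert-butyldimethylsilyloxy)longipin-2-ene-1,9-dione (tricyclic diketone, configuration as in 31)
Conditions: (NH4)2Ce(NO3)6 (2.2 equiv), NaHCO3, MeCN (0.005 M), −30 to 0 °C
Reagents that add atoms: none
Why: Oxidative coupling of two enol silanes by tetravalent cerium, a known way to 1,4-diketones, in which one-electron oxidation of the C9 enol silane gives a radical cation centred on C10 that adds to C11 of the silyloxy diene (4-exo-trig) and the silyloxyallyl radical so formed is oxidised at once with loss of both silyl groups, which makes the closure irreversible; C10 and C11 can be joined only on the face allowed by the cis C4–C5 fusion and the C6–C9 tether, so both new stereocentres follow from C4 and C5.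

Step 20
Reactants: 26 7-(tert-butyldimethylsilyloxy)longipin-2-ene-1,9-dione
Product: 27 7-hydroxylongipin-2-ene-1,9-dione
Conditions: HF (48% aq.), MeCN, 0 to 23 °C
Reagents that add atoms: none
Why: Silyl ether cleavage with HF is acidic, so the beta-hydroxy ketone that is set free should undergo neither retro-aldol cleavage nor elimination, and the enone and the cyclobutane tolerate it.

Step 21
Reactants: 27 7-hydroxylongipin-2-ene-1,9-dione; 28 tiglaldehyde ((E)-2-methylbut-2-enal)
Product: 30 9-hydroxy-7-[(E)-2-methylbut-2-enoyloxy]longipin-2-en-1-one (7,9-anti), via hemiacetal 29 (not isolated)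
Conditions: SmI2 (0.3 equiv, premixed with 28), 28 (8 equiv), THF, −10 °C
Reagents that add atoms: none
Why: Evans–Tishchenko reduction, in which the C7 hydroxyl and the aldehyde form hemiacetal 29, trivalent samarium ties its oxygen to the C9 carbonyl and the hemiacetal hydrogen passes to C9 through a six-membered transition state from the face that carries O7, which sets C9 with the 7,9-anti relation of the target and leaves the tiglate on O7; premixing SmI2 with the aldehyde keeps reducing divalent samarium away from the strained diketone.

Step 22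
Reactants: 30 9-hydroxy-7-[(E)-2-methylbut-2-enoyloxy]longipin-2-en-1-one
Product: 31 CNP0257816.1, (4R,5S,7R,9R,10R,11R)-9-(3-methylbut-2-enoyloxy)-7-[(E)-2-methylbut-2-enoyloxy]longipin-2-en-1-one
Conditions: 3-methylbut-2-enoyl chloride, pyridine, DMAP (cat.), CH2Cl2, 0 to 23 °C
Reagents that add atoms: 3-methylbut-2-enoyl chloride, CC(C)=CC(=O)Cl
Why: Acylation (esterification) of the hindered C9 alcohol with the acid chloride under nucleophilic catalysis, with pyridine too weak a base to deconjugate the senecioyl group by way of a vinylketene and with the tiglate on O7 unable to migrate to the trans-disposed O9.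

**Compound list**

1 | (S)-pantolactone | O[C@@H]1C(=O)OCC1(C)C | starting material
2 | (3S)-3-(tert-butyldimethylsilyloxy)-4,4-dimethyloxolan-2-one | CC(C)(C)[Si](C)(C)O[C@@H]1C(=O)OCC1(C)C | intermediate
3 | (3S)-3-(tert-butyldimethylsilyloxy)-4,4-dimethyloxolan-2-ol (anomer mixture) | CC(C)(C)[Si](C)(C)O[C@@H]1C(O)OCC1(C)C | intermediate
4 | (2S)-2-(tert-butyldimethylsilyloxy)-4-hydroxy-3,3-dimethylbutanal, open form of 3 | O=C[C@@H](O[Si](C)(C)C(C)(C)C)C(C)(C)CO | intermediate (not isolated)
5 | (2E,4R)-4-(tert-butyldimethylsilyloxy)-6-hydroxy-N-methoxy-N,5,5-trimethylhex-2-enamide | CON(C)C(=O)/C=C/[C@@H](O[Si](C)(C)C(C)(C)C)C(C)(C)CO | intermediate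
6 | (4R)-4-(tert-butyldimethylsilyloxy)-6-hydroxy-N-methoxy-N,5,5-trimethylhexanamide | CON(C)C(=O)CC[C@@H](O[Si](C)(C)C(C)(C)C)C(C)(C)CO | intermediate
7 | (4R)-4-(tert-butyldimethylsilyloxy)-N-methoxy-N,5,5-trimethyl-6-oxohexanamide | CON(C)C(=O)CC[C@@H](O[Si](C)(C)C(C)(C)C)C(C)(C)C=O | intermediate
8 | (4R)-4-(tert-butyldimethylsilyloxy)-N-methoxy-N,5,5-trimethylhept-6-enamide | CON(C)C(=O)CC[C@@H](O[Si](C)(C)C(C)(C)C)C(C)(C)C=C | intermediate
9 | bromomagnesium alkoxide (chelated tetrahedral adduct of 8 and the vinyl Grignard reagent) | C=CC(O[Mg]Br)(N(C)OC)CC[C@@H](O[Si](C)(C)C(C)(C)C)C(C)(C)C=C | intermediate (not isolated)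
10 | (6R)-6-(tert-butyldimethylsilyloxy)-7,7-dimethylnona-1,8-dien-3-one | C=CC(=O)CC[C@@H](O[Si](C)(C)C(C)(C)C)C(C)(C)C=C | intermediate
11 | (5R)-5-(tert-butyldimethylsilyloxy)-4,4-dimethylcyclohept-2-en-1-one | O=C1C=CC(C)(C)[C@H](O[Si](C)(C)C(C)(C)C)CC1 | intermediate
12 | (E)-pent-3-en-2-one | C/C=C/C(C)=O | starting material
13 | lithium (E)-penta-1,3-dien-2-olate | [Li+].[O-]C(=C)/C=C/C | intermediate (not isolated)
14 | (E)-2-(tert-butyldimethylsilyloxy)penta-1,3-diene | C=C(O[Si](C)(C)C(C)(C)C)/C=C/C | intermediate
15 | Diels–Alder adduct: cis-fused bicyclo[5.4.0]undecenone, C10 ketone, C1 TBS enol ether, C3 methyl cis to C10, C7 OTBS cis to H4 and H5 | O=C1[C@H]2[C@@H](C)C=C(O[Si](C)(C)C(C)(C)C)C[C@H]2C(C)(C)[C@H](O[Si](C)(C)C(C)(C)C)CC1 | intermediate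
16 | potassium C9=C10 enolate of 15 | C1=C([O-])[C@H]2[C@@H](C)C=C(O[Si](C)(C)C(C)(C)C)C[C@H]2C(C)(C)[C@H](O[Si](C)(C)C(C)(C)C)C1.[K+] | intermediate (not isolated)
17 | C9-hydroxy C10-ketone (C9 epimers) | O=C1[C@H]2[C@@H](C)C=C(O[Si](C)(C)C(C)(C)C)C[C@H]2C(C)(C)[C@H](O[Si](C)(C)C(C)(C)C)CC1O | intermediate
18 | C9 triethylsilyl ether of 17 | O=C1[C@H]2[C@@H](C)C=C(O[Si](C)(C)C(C)(C)C)C[C@H]2C(C)(C)[C@H](O[Si](C)(C)C(C)(C)C)CC1O[Si](CC)(CC)CC | intermediate
19 | C10 exocyclic alkene with C9 OTES and C1 TBS enol ether | C=C1[C@H]2[C@@H](C)C=C(O[Si](C)(C)C(C)(C)C)C[C@H]2C(C)(C)[C@H](O[Si](C)(C)C(C)(C)C)CC1O[Si](CC)(CC)CC | intermediate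
20 | C1 enone (C2=C3) with C10=CH2 and C9 OTES | C=C1[C@H]2C(C)=CC(=O)C[C@H]2C(C)(C)[C@H](O[Si](C)(C)C(C)(C)C)CC1O[Si](CC)(CC)CC | intermediate
21 | C1 enone with C9 OH and C10=CH2 | C=C1[C@H]2C(C)=CC(=O)C[C@H]2C(C)(C)[C@H](O[Si](C)(C)C(C)(C)C)CC1O | intermediate
22 | C1 enone with C9 ketone and C10=CH2 (alpha-methylene ketone) | C=C1[C@H]2C(C)=CC(=O)C[C@H]2C(C)(C)[C@H](O[Si](C)(C)C(C)(C)C)CC1=O | intermediate
23 | C1 enone with C9 triethylsilyl enol ether (C9=C10, CH3 on C10) | CC[Si](CC)(CC)OC1=C(C)[C@H]2C(C)=CC(=O)C[C@H]2C(C)(C)[C@H](O[Si](C)(C)C(C)(C)C)C1 | intermediate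
24 | lithium C1=C11 dienolate of 23 | CC[Si](CC)(CC)OC1=C(C)[C@H]2C(C)=CC([O-])=C[C@H]2C(C)(C)[C@H](O[Si](C)(C)C(C)(C)C)C1.[Li+] | intermediate (not isolated)
25 | bis(enol silane): C9 OTES (C9=C10), C1 OTMS (C1=C11), C2=C3 | CC[Si](CC)(CC)OC1=C(C)[C@H]2C(C)=CC(O[Si](C)(C)C)=C[C@H]2C(C)(C)[C@H](O[Si](C)(C)C(C)(C)C)C1 | intermediate
26 | 7-(tert-butyldimethylsilyloxy)longipin-2-ene-1,9-dione | CC(C)(C)[Si](C)(C)O[C@@H]1CC(=O)[C@@]2(C)[C@@H]3C(=O)C=C(C)[C@H]2[C@@H]3C1(C)C | intermediate
27 | 7-hydroxylongipin-2-ene-1,9-dione | O[C@@H]1CC(=O)[C@@]2(C)[C@@H]3C(=O)C=C(C)[C@H]2[C@@H]3C1(C)C | intermediate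
28 | tiglaldehyde, (E)-2-methylbut-2-enal | C/C=C(\C)C=O | starting material
29 | C7 hemiacetal of 27 with 28 | C/C=C(\C)C(O)O[C@@H]1CC(=O)[C@@]2(C)[C@@H]3C(=O)C=C(C)[C@H]2[C@@H]3C1(C)C | intermediate (not isolated)
30 | 9-hydroxy-7-[(E)-2-methylbut-2-enoyloxy]longipin-2-en-1-one | C/C=C(\C)C(=O)O[C@@H]1C[C@@H](O)[C@@]2(C)[C@@H]3C(=O)C=C(C)[C@H]2[C@@H]3C1(C)C | intermediate
31 | CNP0257816.1 | C/C=C(\C)C(=O)O[C@@H]1C[C@@H](OC(=O)C=C(C)C)[C@@]2(C)[C@@H]3C(=O)C=C(C)[C@H]2[C@@H]3C1(C)C | target

**Step count and risks**

Total step count: 22. Longest linear sequence: 21 steps (1 to 31 through steps 1–8 and 10–22; step 9 is a one-step side branch).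

Steps most likely to fail:

Step 19. After one-electron oxidation, closure to the strained four-membered ring may be slower than proton loss from the oxidised C9 enol silane (which would return an enone), capture by nitrate, or intermolecular coupling. The fallback replaces the oxidative closure by a polar one and sets out from 25. N-bromosuccinimide at −78 °C in THF should brominate the less hindered and more labile trimethylsilyl dienol ether at C11, from the face away from C10, to give the C11 bromo enone F1, in which the C9 triethylsilyl enol ether is kept. Tris(dimethylamino)sulfonium difluorotrimethylsilicate in THF at −40 to 0 °C would then release the C10 enolate at one defined position, and this enolate displaces the neighbouring bromide with inversion (intramolecular enolate alkylation, 4-exo-tet). The fallback comes back to the route at 26.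

Step 10. The cycloaddition may stall at the neopentyl carbon C5, may take a stepwise course with loss of the silyl group, or may show insufficient preference for the face anti to the C7 oxygen; a stronger aluminium Lewis acid (AlBr3 with a little AlMe3) would be tried first within the step. The fallback is an anionic double Michael annulation and sets out from 11 and the lithium dienolate 13 made as in step 9. The CH2 terminus of 13 adds to C5 of 11 in THF at −78 °C to give the monocyclic C10 enolate F2. On warming, C4 of F2 closes onto C3 of the pendant enone to give the bicyclic C1 enolate F3, which is trapped with TBSOTf. The fallback comes back to the route at 15.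

Step 21. Hemiacetal formation by the conjugated, less electrophilic aldehyde may be too unfavourable for hydride transfer, or the samarium reagent may reduce the enal instead. The fallback separates the reduction from the introduction of the tiglate and sets out from 27. Evans–Tishchenko reduction with acetaldehyde and SmI2 should give the 7-acetate 9-alcohol F4 with the same 7,9-anti relation. Acylation of C9 with 3-methylbut-2-enoyl chloride, pyridine and DMAP gives the 7-acetate 9-senecioate F5. Methanolysis with K2CO3 in MeOH at 0 °C should remove the acetate faster than the conjugated, beta,beta-disubstituted senecioate to give the 7-alcohol 9-senecioate F6. Acylation of C7 with (E)-2-methylbut-2-enoyl chloride, pyridine and DMAP brings the fallback back to the route at 31.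

**Further compounds**

F1 | step 19 | C11 bromo C1 enone with C9 triethylsilyl enol ether | CC[Si](CC)(CC)OC1=C(C)[C@H]2C(C)=CC(=O)[C@H](Br)[C@H]2C(C)(C)[C@H](O[Si](C)(C)C(C)(C)C)C1
F2 | step 10 | monocyclic lithium C10 enolate carrying the pentenone side chain on C5 | [Li+].[O-]C1=C[C@@H](CC(=O)/C=C/C)C(C)(C)[C@H](O[Si](C)(C)C(C)(C)C)CC1
F3 | step 10 | bicyclic lithium C1 enolate (C1=C2) with C10 ketone | O=C1[C@H]2[C@@H](C)C=C([O-])C[C@H]2C(C)(C)[C@H](O[Si](C)(C)C(C)(C)C)CC1.[Li+]
F4 | step 21 | 7-acetoxy-9-hydroxylongipin-2-en-1-one | CC(=O)O[C@@H]1C[C@@H](O)[C@@]2(C)[C@@H]3C(=O)C=C(C)[C@H]2[C@@H]3C1(C)C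
F5 | step 21 | 7-acetoxy-9-(3-methylbut-2-enoyloxy)longipin-2-en-1-one | CC(=O)O[C@@H]1C[C@@H](OC(=O)C=C(C)C)[C@@]2(C)[C@@H]3C(=O)C=C(C)[C@H]2[C@@H]3C1(C)C
F6 | step 21 | 7-hydroxy-9-(3-methylbut-2-enoyloxy)longipin-2-en-1-one | O[C@@H]1C[C@@H](OC(=O)C=C(C)C)[C@@]2(C)[C@@H]3C(=O)C=C(C)[C@H]2[C@@H]3C1(C)C
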